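The numbers in the tables stem from a simulated flask from invented constants; scatter was added.

How much J stands after 8.0 h in five flasks that hold the same G and differ in E?

| flask | E | G | remark | time |
|---|---|---|---|---|
| noon | 0.027 M | 0.045 M | run made earlier |  |
| summer | 0.29 M | 0.045 M | run made earlier |  |
| teal | 0.025 M | 0.0450 M |  | 8.0 h |
| green | 0.050 M | 0.0450 M |  | 8.0 h |
| blue | 0.10 M | 0.0450 M |  | 8.0 h |
| grey | 0.20 M | 0.0450 M |  | 8.0 h |
| amber | 0.40 M | 0.0450 M |  | 8.0 h |

- noon (time / h: J / %, E / %): 0.417: 0, 91.3; 1.00: 0.8, 81.6; 2.50: 1.4, 61.6; 6.00: 3.9, 37.1
- summer (time / h: J / %, E / %): 0.417: 0.8, 93.3; 1.00: 0.5, 88.8; 2.50: 0.6, 84.8; 6.00: 0, 84.1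

(readings scatter by 0.5 percentage points)

1. [J] at the end for teal, green, blue, grey, amber, in this order
2. the course of these numbers from the first flask to the last (hardly changes / falls all the way / rises all the way / rises, then falls / falls, then rises)

- "hardly changes" means that all values lie within two and a half points (for a concentration: within two and a half percent of the largest)

J comes late: in the noon run it reads 0% at 0.417 h and 3.9% at 6.00 h, while E has fallen to 37.1%. So we take J as a second addition of G onto a first adduct made from E and G, and J then needs that adduct and G side by side. Two times say whether they meet.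

The first is 4.92 h, the life of E against the G charge. We read it from noon's fall in E up to 1.00 h, treating E as pseudo-first-order with G as charged. The second is the life of G against the E charge, which is that time multiplied by the G charge over the E charge.

The summer run tests this. There the life of G is 0.763 h, and E already reads 84.8% at 2.50 h and 84.1% at 6.00 h. It has lost 0.0461 M, about the G charge of 0.045 M, so G is the limiting reagent there.

The two times cross where the E charge equals 0.0450 M. Below that, as in teal, we expect G to outlast E, with the small E charge limiting the adduct; above it, as in amber, we expect G to last a shorter time than E and to go to E rather than to the adduct. We therefore expect a row that rises, then falls, with its top near that crossing, closest to green.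

The forecast reads 0.0015 M, 0.0019 M, 0.0016 M, 8.500 × 10⁻⁴ M, 3.500 × 10⁻⁴ M, with the course rises, then falls.

The flasks give 0.00158 M, 0.00164 M, 9.77 × 10⁻⁴ M, 3.66 × 10⁻⁴ M, 1.44 × 10⁻⁴ M, with the course rises, then falls.

    E + G → Z + Q (k = 4.90 /M/h)
    2 E → L (k = 0.00420 /M/h)
    G + Z ⇌ J + Q (K = 0.220, k = 0.700 /M/h)

The row turns at 0.038 M, a little below our crossing. In teal the life of G is 8.85 h, and G keeps 56.4% of its charge at the end; the time given and the depletion of G act together on teal's J, which stands at 0.00158 M, against 0.00296 M at 80.0 h and 0.00256 M with G held at its charge. In amber that life is 0.553 h, and G stands at 0.127% of its charge at 4.00 h. The depletion of G is one part of amber's low J: with G held at its charge, amber ends at 0.00930 M instead of 1.44 × 10⁻⁴ M.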